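**Retrosynthetic overview**

- The strategy rests on ring D. It is a phenol whose carbon D1 (ortho to the D6 hydroxyl) is tied through CH2 to C6 of ring A and whose carbon D3 (para to the D6 hydroxyl) is tied through CH2 to ring E. C6 is the only free position ortho to O5, so a Claisen shift from O5 plants CH2–C(=CH2)–C(=O)CH3 at C6; its carbons become D1, D2, D6 and D5.
- Key disconnection: ring D is opened to the 2-siloxy-1,3-diene on the C6 methylene and the ring-E aryl ethynyl ketone. The Diels–Alder reaction forms D5–D4 and D2–D3, DDQ aromatises, and the diaryl ketone left at D3 is later reduced to the D–E methylene.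
- End game: the 2-hydroxybenzyl group (ring G) goes onto C8, the only free carbon of ring A. The phenyl group (ring B) is added last to C2 of the fully benzylated chromone by enantioselective conjugate addition, and neutral hydrogenolysis frees the phenols without touching C2.
- Ring order: rings A and C are bought as 5,7-dihydroxychromone; rings E and F are joined by Negishi coupling; ring D is built de novo; ring G is attached; ring B comes last. Rings E and F carry benzyl ethers throughout.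

Key step: step 12

Assumption: (R)-t-BuPyOx is taken as the ligand enantiomer that gives 2S, by analogy with the facial sense of this ligand class on cyclic enones; if the sense proves opposite, the antipodal ligand is used under the same conditions.

**Route**

Step 1
Reactants: 1 methyl vinyl ketone
Product: 2 3-(hydroxymethyl)but-3-en-2-one
Conditions: HCHO (37% aq.), DABCO (cat.), THF, rt
Reagents that add atoms: formaldehyde, C=O
Why: Morita–Baylis–Hillman reaction, in which DABCO adds to the enone, the resulting enolate adds to formaldehyde and loss of the amine returns the α-(hydroxymethyl) enone.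

Step 2
Reactants: 2 3-(hydroxymethyl)but-3-en-2-one
Product: 3 3-(bromomethyl)but-3-en-2-one
Conditions: PBr3, Et2O, 0 °C
Reagents that add atoms: phosphorus tribromide, BrP(Br)Br
Why: Nucleophilic substitution of the primary allylic alcohol by bromide; direct and allylically transposed displacement give the same bromide because the allyl unit is symmetric about its central carbon.

Step 3
Reactants: 4 5,7-dihydroxy-4H-chromen-4-one
Product: 5 5-hydroxy-7-(methoxymethoxy)-4H-chromen-4-one
Conditions: MOMCl (1.1 equiv), K2CO3, acetone, 0 °C to rt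
Reagents that add atoms: chloromethyl methyl ether, COCCl
Why: Williamson-type alkylation that should go to O7 alone, since the 7-hydroxyl is the acidic free phenol while the 5-hydroxyl is held in a hydrogen bond to the C4 carbonyl.

Step 4
Reactants: 5 5-hydroxy-7-(methoxymethoxy)-4H-chromen-4-one; 3 3-(bromomethyl)but-3-en-2-one
Product: 6 7-(methoxymethoxy)-5-[(2-methylidene-3-oxobutyl)oxy]-4H-chromen-4-one
Conditions: K2CO3, DMF, 0 °C to rt
Reagents that add atoms: none
Why: Williamson O-alkylation of the 5-phenoxide by the very electrophilic 2-(bromomethyl) enone, where SN2 and SN2' displacement lead to the same ether.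

Step 5
Reactants: 6 7-(methoxymethoxy)-5-[(2-methylidene-3-oxobutyl)oxy]-4H-chromen-4-one
Product: 7 5-hydroxy-7-(methoxymethoxy)-6-(2-methylidene-3-oxobutyl)-4H-chromen-4-one
Conditions: Eu(fod)3 (10 mol%), BHT (cat.), CHCl3, 60 °C
Reagents that add atoms: none
Why: Aromatic Claisen rearrangement ([3,3] shift) accelerated by chelation of europium tris(6,6,7,7,8,8,8-heptafluoro-2,2-dimethyl-3,5-octanedionate) between O4 and O5, which can only deliver the allyl terminus to C6 because the other ortho position, C4a, is the ring fusion, and which should spare the enone at this temperature.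

Step 6
Reactants: 7 5-hydroxy-7-(methoxymethoxy)-6-(2-methylidene-3-oxobutyl)-4H-chromen-4-one
Product: 8 5-(tert-butyldimethylsilyloxy)-6-[3-(tert-butyldimethylsilyloxy)-2-methylidenebut-3-en-1-yl]-7-(methoxymethoxy)-4H-chromen-4-one
Conditions: TBSOTf (2.3 equiv), Et3N, CH2Cl2, −78 to 0 °C; used crude after filtration through basic alumina
Reagents that add atoms: tert-butyldimethylsilyl trifluoromethanesulfonate, CC(C)(C)[Si](C)(C)OS(=O)(=O)C(F)(F)F
Why: Soft enolisation with silyl triflate and amine, which silylates the 5-hydroxyl and turns the methyl ketone (its only enolisable side) into the cross-conjugated 2-siloxy-1,3-diene.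

Step 7
Reactants: 9 3-bromo-2-hydroxybenzaldehyde
Product: 10 2-(benzyloxy)-3-bromobenzaldehyde
Conditions: BnBr, K2CO3, DMF, rt
Reagents that add atoms: benzyl bromide, BrCc1ccccc1
Why: Williamson etherification of the phenol.

Step 8
Reactants: 11 [2-(benzyloxy)phenyl]methanol
Product: 12 1-(benzyloxy)-2-(bromomethyl)benzene
Conditions: PBr3, CH2Cl2, 0 °C
Reagents that add atoms: phosphorus tribromide, BrP(Br)Br
Why: Nucleophilic substitution of the benzylic alcohol by bromide.

Step 9
Reactants: 12 1-(benzyloxy)-2-(bromomethyl)benzene; 10 2-(benzyloxy)-3-bromobenzaldehyde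
Product: 14 2-(benzyloxy)-3-[2-(benzyloxy)benzyl]benzaldehyde, via benzylzinc bromide 13 (not isolated)
Conditions: Zn dust, LiCl, THF, rt; then 10, Pd(OAc)2 (2 mol%), SPhos (4 mol%), THF, rt
Reagents that add atoms: zinc, [Zn] (held only in intermediate 13)
Why: Zinc insertion into the benzylic C–Br bond followed by Negishi coupling (oxidative addition of the aryl bromide to zerovalent palladium, transmetalation, reductive elimination), which should outpace uncatalysed addition of the benzylzinc halide to the aldehyde.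

Step 10
Reactants: 14 2-(benzyloxy)-3-[2-(benzyloxy)benzyl]benzaldehyde
Product: 15 rac-1-{2-(benzyloxy)-3-[2-(benzyloxy)benzyl]phenyl}prop-2-yn-1-ol
Conditions: ethynylmagnesium bromide, THF, −78 to 0 °C; aq. NH4Cl
Reagents that add atoms: ethynylmagnesium bromide, C#C[Mg]Br
Why: Grignard 1,2-addition to the aldehyde; the carbinol centre is formed racemic and is removed in the next step.

Step 11
Reactants: 15 rac-1-{2-(benzyloxy)-3-[2-(benzyloxy)benzyl]phenyl}prop-2-yn-1-ol
Product: 16 1-{2-(benzyloxy)-3-[2-(benzyloxy)benzyl]phenyl}prop-2-yn-1-one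
Conditions: MnO2 (activated), CH2Cl2, rt
Reagents that add atoms: none
Why: MnO2 oxidation of an alcohol that is both benzylic and propargylic, giving the aryl ethynyl ketone.

Step 12
Reactants: 8 5-(tert-butyldimethylsilyloxy)-6-[3-(tert-butyldimethylsilyloxy)-2-methylidenebut-3-en-1-yl]-7-(methoxymethoxy)-4H-chromen-4-one; 16 1-{2-(benzyloxy)-3-[2-(benzyloxy)benzyl]phenyl}prop-2-yn-1-one
Product: 18 6-{5-[2-(benzyloxy)-3-(2-(benzyloxy)benzyl)benzoyl]-2-(tert-butyldimethylsilyloxy)benzyl}-5-(tert-butyldimethylsilyloxy)-7-(methoxymethoxy)-4H-chromen-4-one, via cyclohexa-1,4-diene cycloadduct 17 (not isolated)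
Conditions: PhMe, BHT (cat.), 105 °C, sealed tube; then DDQ (1.1 equiv), rt
Reagents that add atoms: none
Why: A thermal, concerted but asynchronous normal-electron-demand Diels–Alder reaction joins the s-cis 2-siloxy-1,3-diene of 8 to the ethynyl ketone of 16, the closest known reaction type being the cycloaddition of 2-siloxydienes with ynones followed by dehydrogenation to para-acyl aryl silyl ethers. Ring D closes by intermolecular [4+2] cycloaddition that forms D5–D4 and D2–D3 in one event, and DDQ then takes hydride from a doubly allylic CH2 of the 1,4-cyclohexadiene 17, loss of a proton giving the arene. No stereocentre is formed. The step needs the orientation in which the aroyl group ends para to the siloxy carbon D6 and meta to D1: the oxygen lone pair puts the largest HOMO coefficient on the terminal CH2 next to the siloxy carbon (D5), which bonds to the β-carbon of the ynone (D4), and this donor should outweigh the alkyl group on D1 that argues for the other orientation. Chemoselectivity rests on the ynone being the only strong dienophile present, the chromone C2=C3 bond being a vinylogous ester, and the benzyl, MOM and silyl ethers being inert to heat and to DDQ at room temperature.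

Step 13
Reactants: 18 6-{5-[2-(benzyloxy)-3-(2-(benzyloxy)benzyl)benzoyl]-2-(tert-butyldimethylsilyloxy)benzyl}-5-(tert-butyldimethylsilyloxy)-7-(methoxymethoxy)-4H-chromen-4-one
Product: 19 6-{5-[2-(benzyloxy)-3-(2-(benzyloxy)benzyl)benzoyl]-2-hydroxybenzyl}-5,7-dihydroxy-4H-chromen-4-one
Conditions: HCl (3 M aq.), MeOH/THF, 50 °C
Reagents that add atoms: none
Why: Acid-catalysed methanolysis cleaves the MOM acetal and both aryl silyl ethers, while the benzyl ethers, the chromone and the diaryl ketone are stable to methanolic acid.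

Step 14
Reactants: 19 6-{5-[2-(benzyloxy)-3-(2-(benzyloxy)benzyl)benzoyl]-2-hydroxybenzyl}-5,7-dihydroxy-4H-chromen-4-one; 20 2-hydroxybenzyl alcohol
Product: 21 6-{5-[2-(benzyloxy)-3-(2-(benzyloxy)benzyl)benzoyl]-2-hydroxybenzyl}-5,7-dihydroxy-8-(2-hydroxybenzyl)-4H-chromen-4-one
Conditions: ZnCl2 (2 equiv), 20 (1.5 equiv), 1,4-dioxane, 80 °C
Reagents that add atoms: none
Why: Friedel–Crafts hydroxybenzylation in which ZnCl2 ionises the benzylic alcohol to a zinc-bound ortho-quinone methide that is attacked by C8, the only free carbon of the phloroglucinol-type ring A and the most nucleophilic arene carbon present, ring D being deactivated by its para-aroyl group and rings E and F being ethers.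

Step 15
Reactants: 21 6-{5-[2-(benzyloxy)-3-(2-(benzyloxy)benzyl)benzoyl]-2-hydroxybenzyl}-5,7-dihydroxy-8-(2-hydroxybenzyl)-4H-chromen-4-one
Product: 22 6-{5-[2-(benzyloxy)-3-(2-(benzyloxy)benzyl)benzyl]-2-hydroxybenzyl}-5,7-dihydroxy-8-(2-hydroxybenzyl)-4H-chromen-4-one
Conditions: Et3SiH (5 equiv), TFA, CH2Cl2, 0 °C to rt
Reagents that add atoms: none
Why: Ionic hydrogenation of the diaryl ketone, in which protonation, hydride transfer, ionisation of the carbinol to a cation stabilised by the para-hydroxyl of ring D and a second hydride transfer give the methylene, while the chromone and the benzyl ethers should not react.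

Step 16
Reactants: 22 6-{5-[2-(benzyloxy)-3-(2-(benzyloxy)benzyl)benzyl]-2-hydroxybenzyl}-5,7-dihydroxy-8-(2-hydroxybenzyl)-4H-chromen-4-one
Product: 23 5,7-bis(benzyloxy)-6-{2-(benzyloxy)-5-[2-(benzyloxy)-3-(2-(benzyloxy)benzyl)benzyl]benzyl}-8-[2-(benzyloxy)benzyl]-4H-chromen-4-one
Conditions: BnBr (excess), K2CO3, Bu4NI (cat.), DMF, 60 °C
Reagents that add atoms: benzyl bromide, BrCc1ccccc1
Why: Fourfold Williamson etherification, with heating so that the hydrogen-bonded 5-hydroxyl is benzylated as well.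

Step 17
Reactants: 23 5,7-bis(benzyloxy)-6-{2-(benzyloxy)-5-[2-(benzyloxy)-3-(2-(benzyloxy)benzyl)benzyl]benzyl}-8-[2-(benzyloxy)benzyl]-4H-chromen-4-one; 24 phenylboronic acid
Product: 25 (2S)-5,7-bis(benzyloxy)-6-{2-(benzyloxy)-5-[2-(benzyloxy)-3-(2-(benzyloxy)benzyl)benzyl]benzyl}-8-[2-(benzyloxy)benzyl]-2-phenylchroman-4-one
Conditions: Pd(OCOCF3)2 (10 mol%), (R)-t-BuPyOx (12 mol%), NH4PF6 (30 mol%), H2O (5 equiv), ClCH2CH2Cl, 60 °C
Reagents that add atoms: none
Why: Palladium-catalysed enantioselective conjugate addition of an arylboronic acid to a chromone (transmetalation, migratory insertion across C2=C3, protonolysis of the palladium enolate), in which the tert-butyl group of the pyridine-oxazoline ligand (R)-4-tert-butyl-2-(pyridin-2-yl)-4,5-dihydrooxazole selects the face of C2 that takes the phenyl group and so sets C2 as S.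

Step 18
Reactants: 25 (2S)-5,7-bis(benzyloxy)-6-{2-(benzyloxy)-5-[2-(benzyloxy)-3-(2-(benzyloxy)benzyl)benzyl]benzyl}-8-[2-(benzyloxy)benzyl]-2-phenylchroman-4-one
Product: 26 (2S)-5,7-dihydroxy-6-{2-hydroxy-5-[2-hydroxy-3-(2-hydroxybenzyl)benzyl]benzyl}-8-(2-hydroxybenzyl)-2-phenylchroman-4-one (CNP0107650.1)
Conditions: H2 (1 atm), Pd/C (10%), EtOAc/MeOH, rt; stopped at full uptake
Reagents that add atoms: none
Why: Catalytic hydrogenolysis of the six aryl benzyl ethers under neutral conditions, which avoids the base- or acid-mediated ring opening to the chalcone that would scramble C2.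

**Compound list**

1 | methyl vinyl ketone | CC(=O)C=C | starting material
2 | 3-(hydroxymethyl)but-3-en-2-one | CC(=O)C(=C)CO | intermediate
3 | 3-(bromomethyl)but-3-en-2-one | CC(=O)C(=C)CBr | intermediate
4 | 5,7-dihydroxy-4H-chromen-4-one | O=c1ccoc2cc(O)cc(O)c12 | starting material
5 | 5-hydroxy-7-(methoxymethoxy)-4H-chromen-4-one | O=c1ccoc2cc(OCOC)cc(O)c12 | intermediate
6 | 7-(methoxymethoxy)-5-[(2-methylidene-3-oxobutyl)oxy]-4H-chromen-4-one | CC(=O)C(=C)COc1cc(OCOC)cc2occc(=O)c12 | intermediate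
7 | 5-hydroxy-7-(methoxymethoxy)-6-(2-methylidene-3-oxobutyl)-4H-chromen-4-one | CC(=O)C(=C)Cc1c(OCOC)cc2occc(=O)c2c1O | intermediate
8 | 5-(tert-butyldimethylsilyloxy)-6-[3-(tert-butyldimethylsilyloxy)-2-methylidenebut-3-en-1-yl]-7-(methoxymethoxy)-4H-chromen-4-one | C=C(O[Si](C)(C)C(C)(C)C)C(=C)Cc1c(OCOC)cc2occc(=O)c2c1O[Si](C)(C)C(C)(C)C | intermediate
9 | 3-bromo-2-hydroxybenzaldehyde | O=Cc1cccc(Br)c1O | starting material
10 | 2-(benzyloxy)-3-bromobenzaldehyde | O=Cc1cccc(Br)c1OCc1ccccc1 | intermediate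
11 | [2-(benzyloxy)phenyl]methanol | OCc1ccccc1OCc1ccccc1 | starting material
12 | 1-(benzyloxy)-2-(bromomethyl)benzene | BrCc1ccccc1OCc1ccccc1 | intermediate
13 | [2-(benzyloxy)benzyl]zinc bromide | Br[Zn]Cc1ccccc1OCc1ccccc1 | intermediate
14 | 2-(benzyloxy)-3-[2-(benzyloxy)benzyl]benzaldehyde | O=Cc1cccc(Cc2ccccc2OCc2ccccc2)c1OCc1ccccc1 | intermediate
15 | rac-1-{2-(benzyloxy)-3-[2-(benzyloxy)benzyl]phenyl}prop-2-yn-1-ol | C#CC(O)c1cccc(Cc2ccccc2OCc2ccccc2)c1OCc1ccccc1 | intermediate
16 | 1-{2-(benzyloxy)-3-[2-(benzyloxy)benzyl]phenyl}prop-2-yn-1-one | C#CC(=O)c1cccc(Cc2ccccc2OCc2ccccc2)c1OCc1ccccc1 | intermediate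
17 | cyclohexa-1,4-diene cycloadduct of 8 and 16 (1-aroyl-4-siloxy-5-(chromonylmethyl)cyclohexa-1,4-diene) | O=C(C1=CCC(O[Si](C)(C)C(C)(C)C)=C(Cc2c(OCOC)cc3occc(=O)c3c2O[Si](C)(C)C(C)(C)C)C1)c1cccc(Cc2ccccc2OCc2ccccc2)c1OCc1ccccc1 | intermediate
18 | 6-{5-[2-(benzyloxy)-3-(2-(benzyloxy)benzyl)benzoyl]-2-(tert-butyldimethylsilyloxy)benzyl}-5-(tert-butyldimethylsilyloxy)-7-(methoxymethoxy)-4H-chromen-4-one | O=C(c1ccc(O[Si](C)(C)C(C)(C)C)c(Cc2c(OCOC)cc3occc(=O)c3c2O[Si](C)(C)C(C)(C)C)c1)c1cccc(Cc2ccccc2OCc2ccccc2)c1OCc1ccccc1 | intermediate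
19 | 6-{5-[2-(benzyloxy)-3-(2-(benzyloxy)benzyl)benzoyl]-2-hydroxybenzyl}-5,7-dihydroxy-4H-chromen-4-one | O=C(c1ccc(O)c(Cc2c(O)cc3occc(=O)c3c2O)c1)c1cccc(Cc2ccccc2OCc2ccccc2)c1OCc1ccccc1 | intermediate
20 | 2-hydroxybenzyl alcohol | OCc1ccccc1O | starting material
21 | 6-{5-[2-(benzyloxy)-3-(2-(benzyloxy)benzyl)benzoyl]-2-hydroxybenzyl}-5,7-dihydroxy-8-(2-hydroxybenzyl)-4H-chromen-4-one | O=C(c1ccc(O)c(Cc2c(O)c(Cc3ccccc3O)c3occc(=O)c3c2O)c1)c1cccc(Cc2ccccc2OCc2ccccc2)c1OCc1ccccc1 | intermediate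
22 | 6-{5-[2-(benzyloxy)-3-(2-(benzyloxy)benzyl)benzyl]-2-hydroxybenzyl}-5,7-dihydroxy-8-(2-hydroxybenzyl)-4H-chromen-4-one | O=c1ccoc2c(Cc3ccccc3O)c(O)c(Cc3cc(Cc4cccc(Cc5ccccc5OCc5ccccc5)c4OCc4ccccc4)ccc3O)c(O)c12 | intermediate
23 | 5,7-bis(benzyloxy)-6-{2-(benzyloxy)-5-[2-(benzyloxy)-3-(2-(benzyloxy)benzyl)benzyl]benzyl}-8-[2-(benzyloxy)benzyl]-4H-chromen-4-one | O=c1ccoc2c(Cc3ccccc3OCc3ccccc3)c(OCc3ccccc3)c(Cc3cc(Cc4cccc(Cc5ccccc5OCc5ccccc5)c4OCc4ccccc4)ccc3OCc3ccccc3)c(OCc3ccccc3)c12 | intermediate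
24 | phenylboronic acid | OB(O)c1ccccc1 | starting material
25 | (2S)-5,7-bis(benzyloxy)-6-{2-(benzyloxy)-5-[2-(benzyloxy)-3-(2-(benzyloxy)benzyl)benzyl]benzyl}-8-[2-(benzyloxy)benzyl]-2-phenylchroman-4-one | O=C1C[C@@H](c2ccccc2)Oc2c(Cc3ccccc3OCc3ccccc3)c(OCc3ccccc3)c(Cc3cc(Cc4cccc(Cc5ccccc5OCc5ccccc5)c4OCc4ccccc4)ccc3OCc3ccccc3)c(OCc3ccccc3)c21 | intermediate
26 | (2S)-5,7-dihydroxy-6-{2-hydroxy-5-[2-hydroxy-3-(2-hydroxybenzyl)benzyl]benzyl}-8-(2-hydroxybenzyl)-2-phenylchroman-4-one (CNP0107650.1) | O=C1C[C@@H](c2ccccc2)Oc2c(Cc3ccccc3O)c(O)c(Cc3cc(Cc4cccc(Cc5ccccc5O)c4O)ccc3O)c(O)c21 | target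

**Step count and risks**

Total step count: 18. Longest linear sequence: 12 steps (steps 1, 2, 4, 5, 6, then 12 to 18).

Steps most likely to fail:

1. Step 12. The cycloaddition may leak to the other orientation, because the alkyl group on D1 pushes the aroyl group toward the position para to the C6 methylene. The siloxydiene may also dimerise or lose silicon on heating before it adds, or add to the ynone in an open-chain Michael sense. The fallback fixes the orientation by polarity and sets out from ketone 7 and ynone 16. Pyrrolidine (MeOH, rt) adds to 16 to give the enaminone (E)-1-{2-(benzyloxy)-3-[2-(benzyloxy)benzyl]phenyl}-3-(pyrrolidin-1-yl)prop-2-en-1-one F1. Aqueous HCl in THF hydrolyses it to the 3-aryl-3-oxopropanal F2. Et3N-mediated Michael addition of the central carbon of F2 to the α-methylene ketone of 7 makes the D3–D2 bond and gives the keto aldehyde F3. Intramolecular aldol condensation of the methyl ketone onto the aldehyde (PPTS, PhMe, 80 °C; a Robinson-type annulation) makes D5–D4 and gives the 4-aroylcyclohex-2-enone F4. DDQ dehydrogenation gives the para-aroylphenol F5, and HCl in MeOH removes the MOM group to come back to the route at 19.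

2. Step 17. Carbopalladation of the electron-rich, fully substituted chromone may be slower than protodeboronation of the boronic acid, or the facial selectivity may be too low. The fallback sets out from 23. KOH in aqueous EtOH at reflux opens the pyranone with loss of C2 as formate to give the 2-hydroxyacetophenone F9. Claisen–Schmidt condensation with benzaldehyde (KOH, EtOH) gives the 2'-hydroxychalcone F10. NaOAc in EtOH at reflux closes it by oxa-Michael addition to the racemic flavanone F11. Preparative chromatography on a chiral stationary phase separates the enantiomers and comes back to the route at 25.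

3. Step 14. The hydroxybenzylation may spread to ring F or to the new ring G, go on to a second benzylation, or be overtaken by self-condensation of the benzylic alcohol before ring A reacts. The fallback sets out from 19 and replaces the Friedel–Crafts step by halogenation and cross-coupling. N-Iodosuccinimide (DMF, 0 °C) iodinates C8 to give the 8-iodo triol F6. BnBr and K2CO3 in DMF give the tris(benzyl ether) F7. Negishi coupling with the benzylzinc bromide 13 (Pd(OAc)2, SPhos, THF) gives the hexabenzyl diaryl ketone F8. Et3SiH and TFA reduce the ketone to the methylene and come back to the route at 23.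

**Further compounds**

F1 | step 12 | (E)-1-{2-(benzyloxy)-3-[2-(benzyloxy)benzyl]phenyl}-3-(pyrrolidin-1-yl)prop-2-en-1-one | O=C(/C=C/N1CCCC1)c1cccc(Cc2ccccc2OCc2ccccc2)c1OCc1ccccc1
F2 | step 12 | 3-{2-(benzyloxy)-3-[2-(benzyloxy)benzyl]phenyl}-3-oxopropanal | O=CCC(=O)c1cccc(Cc2ccccc2OCc2ccccc2)c1OCc1ccccc1
F3 | step 12 | 2-{2-(benzyloxy)-3-[2-(benzyloxy)benzyl]benzoyl}-4-{[5-hydroxy-7-(methoxymethoxy)-4-oxo-4H-chromen-6-yl]methyl}-5-oxohexanal (mixture of diastereomers) | CC(=O)C(Cc1c(OCOC)cc2occc(=O)c2c1O)CC(C=O)C(=O)c1cccc(Cc2ccccc2OCc2ccccc2)c1OCc1ccccc1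
F4 | step 12 | 6-({5-[2-(benzyloxy)-3-(2-(benzyloxy)benzyl)benzoyl]-2-oxocyclohex-3-en-1-yl}methyl)-5-hydroxy-7-(methoxymethoxy)-4H-chromen-4-one (mixture of diastereomers) | O=C1C=CC(C(=O)c2cccc(Cc3ccccc3OCc3ccccc3)c2OCc2ccccc2)CC1Cc1c(OCOC)cc2occc(=O)c2c1O
F5 | step 12 | 6-{5-[2-(benzyloxy)-3-(2-(benzyloxy)benzyl)benzoyl]-2-hydroxybenzyl}-5-hydroxy-7-(methoxymethoxy)-4H-chromen-4-one | O=C(c1ccc(O)c(Cc2c(OCOC)cc3occc(=O)c3c2O)c1)c1cccc(Cc2ccccc2OCc2ccccc2)c1OCc1ccccc1
F6 | step 14 | 6-{5-[2-(benzyloxy)-3-(2-(benzyloxy)benzyl)benzoyl]-2-hydroxybenzyl}-5,7-dihydroxy-8-iodo-4H-chromen-4-one | O=C(c1ccc(O)c(Cc2c(O)c(I)c3occc(=O)c3c2O)c1)c1cccc(Cc2ccccc2OCc2ccccc2)c1OCc1ccccc1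
F7 | step 14 | 5,7-bis(benzyloxy)-6-{2-(benzyloxy)-5-[2-(benzyloxy)-3-(2-(benzyloxy)benzyl)benzoyl]benzyl}-8-iodo-4H-chromen-4-one | O=C(c1ccc(OCc2ccccc2)c(Cc2c(OCc3ccccc3)c(I)c3occc(=O)c3c2OCc2ccccc2)c1)c1cccc(Cc2ccccc2OCc2ccccc2)c1OCc1ccccc1
F8 | step 14 | 5,7-bis(benzyloxy)-6-{2-(benzyloxy)-5-[2-(benzyloxy)-3-(2-(benzyloxy)benzyl)benzoyl]benzyl}-8-[2-(benzyloxy)benzyl]-4H-chromen-4-one | O=C(c1ccc(OCc2ccccc2)c(Cc2c(OCc3ccccc3)c(Cc3ccccc3OCc3ccccc3)c3occc(=O)c3c2OCc2ccccc2)c1)c1cccc(Cc2ccccc2OCc2ccccc2)c1OCc1ccccc1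
F9 | step 17 | 1-(2,4-bis(benzyloxy)-3-{2-(benzyloxy)-5-[2-(benzyloxy)-3-(2-(benzyloxy)benzyl)benzyl]benzyl}-5-[2-(benzyloxy)benzyl]-6-hydroxyphenyl)ethan-1-one | CC(=O)c1c(O)c(Cc2ccccc2OCc2ccccc2)c(OCc2ccccc2)c(Cc2cc(Cc3cccc(Cc4ccccc4OCc4ccccc4)c3OCc3ccccc3)ccc2OCc2ccccc2)c1OCc1ccccc1
F10 | step 17 | (E)-1-(2,4-bis(benzyloxy)-3-{2-(benzyloxy)-5-[2-(benzyloxy)-3-(2-(benzyloxy)benzyl)benzyl]benzyl}-5-[2-(benzyloxy)benzyl]-6-hydroxyphenyl)-3-phenylprop-2-en-1-one | O=C(/C=C/c1ccccc1)c1c(O)c(Cc2ccccc2OCc2ccccc2)c(OCc2ccccc2)c(Cc2cc(Cc3cccc(Cc4ccccc4OCc4ccccc4)c3OCc3ccccc3)ccc2OCc2ccccc2)c1OCc1ccccc1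
F11 | step 17 | rac-5,7-bis(benzyloxy)-6-{2-(benzyloxy)-5-[2-(benzyloxy)-3-(2-(benzyloxy)benzyl)benzyl]benzyl}-8-[2-(benzyloxy)benzyl]-2-phenylchroman-4-one | O=C1CC(c2ccccc2)Oc2c(Cc3ccccc3OCc3ccccc3)c(OCc3ccccc3)c(Cc3cc(Cc4cccc(Cc5ccccc5OCc5ccccc5)c4OCc4ccccc4)ccc3OCc3ccccc3)c(OCc3ccccc3)c21
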